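## Retrosynthetic overview

1. The last bond made is the C4–O–acetyl bond. A chiral acyl-transfer catalyst acetylates only the (1S,4R,5S,6R,7S) half of a racemic endo-4-alcohol, so one C–O bond formation completes the constitution and fixes the absolute configuration. The aryl silyl ether comes off in the same flask.
2. The 4-alcohol comes from the 4,8-dione by site- and face-selective 1,2-reduction of the enone carbonyl, which sets C4.
3. The dione comes from a cationic [5+2] union of a p-quinone monoketal with an (E)-propenylarene. This forms C1–C7 and C5–C6 and sets C1, C5, C6 and C7 relative to each other.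
4. The monoketal comes from 2,3,4-trimethoxyphenol by O-allylation, Claisen shift and oxidative C–O ketalisation.
5. Ring order: the bought phenol ring becomes the six-membered ring C1-C2-C3-C4-C5-C8. The cyclopentanone C1-C7-C6-C5-C8, and with it the bicyclo[3.2.1] frame, closes in the [5+2] step. The syringyl ring is bought.

Assumption: 2,3,4-trimethoxyphenol and the E isomer of flavour-grade 4-propenylsyringol are taken as catalogue items.

Locants used for all bicyclic compounds: C1 allyl bridgehead, C2=C3(OMe), C4, C5 OMe bridgehead, C6 (aryl), C7 (methyl), C8 bridging C=O. "Endo" means on the face of the other large bridge, anti to C8.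

## Route

**Step 1**
Reactants: 1 2,3,4-trimethoxyphenol
Product: 2 1-(allyloxy)-2,3,4-trimethoxybenzene
Conditions: allyl bromide, K2CO3, acetone, reflux
Reagents that add atoms: allyl bromide, C=CCBr
Why: Williamson O-allylation (SN2 of the phenoxide on allyl bromide) is reliable on this phenol and forms no stereocentre.

**Step 2**
Reactants: 2 1-(allyloxy)-2,3,4-trimethoxybenzene
Product: 3 6-allyl-2,3,4-trimethoxyphenol
Conditions: PhNEt2, 200 °C
Reagents that add atoms: none
Why: In this aromatic Claisen [3,3] rearrangement one ortho carbon carries OMe, so the allyl group ends at the only free ortho carbon and tautomerisation restores the phenol, with no stereocentre formed.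

**Step 3**
Reactants: 3 6-allyl-2,3,4-trimethoxyphenol
Product: 4 2-allyl-4,4,5,6-tetramethoxycyclohexa-2,5-dien-1-one
Conditions: PhI(OAc)2, MeOH, 0 °C
Reagents that add atoms: methanol, CO
Why: In this iodine(III) oxidative dearomatisation of a 4-methoxyphenol, the aryloxy-iodane loses PhI and methanol is captured at the OMe-stabilised para carbon, giving the achiral p-quinone monoketal while the isolated allyl group is untouched.

**Step 4**
Reactants: 4 2-allyl-4,4,5,6-tetramethoxycyclohexa-2,5-dien-1-one; 5 (E)-2,6-dimethoxy-4-(prop-1-en-1-yl)phenol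
Product: 7 (±)-(1S*,5R*,6R*,7S*)-1-allyl-6-[4-(tert-butyldimethylsilyloxy)-3,5-dimethoxyphenyl]-3,5-dimethoxy-7-methylbicyclo[3.2.1]oct-2-ene-4,8-dione (6-endo-aryl 7-exo-methyl), via propenylsyringol TBS ether 6 (not isolated)
Conditions: 5 (1.2 equiv), TBSOTf, 2,6-lutidine, CH2Cl2, 0 °C; then 4, TMSOTf (20 mol %), −78 → −40 °C; Et3N then NaHCO3 quench
Reagents that add atoms: tert-butyldimethylsilyl triflate, CC(C)(C)[Si](C)(C)OS(=O)(=O)C(F)(F)F
Why: In this Büchi-type cationic [5+2] cycloaddition TMSOTf ionises the ketal to the 4-methoxyphenoxenium (pentadienyl) cation, the nucleophilic CHMe terminus of the silyl-masked styrene bonds to the allyl-bearing carbon rather than to the deactivated dimethoxy-substituted C=C, and the enol-ether carbon C5 closes on the benzylic cation, so the E alkene gives trans Me/Ar, stacking of the aryl under the cationic three-carbon unit gives endo-aryl/exo-methyl, and the C4 oxocarbenium loses its methyl to MeOTMS (Me2O out, TMSOTf regenerated) to leave the racemic dione.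

**Step 5**
Reactants: 7 the (±)-4,8-dione
Product: 8 (±)-(1S*,4R*,5S*,6R*,7S*)-1-allyl-6-[4-(tert-butyldimethylsilyloxy)-3,5-dimethoxyphenyl]-4-hydroxy-3,5-dimethoxy-7-methylbicyclo[3.2.1]oct-2-en-8-one (4-OH endo and syn to the aryl)
Conditions: NaBH4 (1 equiv), CeCl3·7H2O, MeOH/CH2Cl2, −78 °C; acetone then pH 7 buffer
Reagents that add atoms: none
Why: In this Luche 1,2-reduction the hard Ce(III)/methanol-modified borohydride takes the enone carbonyl C4 while C8 is shielded between two fully substituted bridgeheads, and the endo aryl at C6 blocks the lower face so hydride arrives from the C8-bridge face and sets the endo 4-OH, with cold neutral work-up avoiding retro-aldol of the β-hydroxy ketone.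

**Step 6 (key step)**
Reactants: 8 the (±)-endo-4-alcohol
Product: 10 (1S,4R,5S,6R,7S)-1-allyl-6-(4-hydroxy-3,5-dimethoxyphenyl)-3,5-dimethoxy-7-methyl-8-oxobicyclo[3.2.1]oct-2-en-4-yl acetate, via silylated acetate 9 (not isolated)
Conditions: Ac2O (0.45 equiv), (2R,3S)-HyperBTM (5–10 mol %), i-Pr2NEt (0.5 equiv), CHCl3, −20 °C, to ca. 40 % conversion (HPLC); then THF, TBAF/AcOH (1:1), 0 °C; chromatography
Reagents that add atoms: acetic anhydride, CC(=O)OC(C)=O
Why: Proposed new method: an acylative kinetic resolution of a bridged 2-methoxy-allylic (enol-ether) carbinol next to a quaternary centre, in which Ac2O forms the N-acetyl isothiouronium acetate (acyl C=O locked syn to S by the 1,5-O···S contact, one face blocked by the catalyst phenyl), the electron-rich C2=C3 enol-ether π bond stacks on the cationic heterocycle while the quaternary C5 points away and acetate deprotonates the OH, an arrangement that only the (4R) enantiomer can reach (its π-side/alkyl-side layout maps onto the (S)-1-arylethanol series that this catalyst hand acylates fastest) and that in the antipode pushes C5-OMe and the C6 aryl into the catalyst phenyl, while the neopentyl endo OH has almost no uncatalysed background, so the new C–O(acyl) bond selects the absolute configuration of all five stereocentres; the closest known reaction type is isothiourea or planar-chiral DMAP kinetic resolution of simple benzylic and allylic secondary alcohols, and buffered fluoride then removes only the aryl silyl ether.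

## Compound list

1 | 2,3,4-trimethoxyphenol | COc1ccc(O)c(OC)c1OC | starting material
2 | 1-(allyloxy)-2,3,4-trimethoxybenzene | C=CCOc1ccc(OC)c(OC)c1OC | intermediate
3 | 6-allyl-2,3,4-trimethoxyphenol | C=CCc1cc(OC)c(OC)c(OC)c1O | intermediate
4 | 2-allyl-4,4,5,6-tetramethoxycyclohexa-2,5-dien-1-one | C=CCC1=CC(OC)(OC)C(OC)=C(OC)C1=O | intermediate
5 | (E)-2,6-dimethoxy-4-(prop-1-en-1-yl)phenol | C/C=C/c1cc(OC)c(O)c(OC)c1 | starting material
6 | (E)-tert-butyl[2,6-dimethoxy-4-(prop-1-en-1-yl)phenoxy]dimethylsilane (not isolated) | C/C=C/c1cc(OC)c(O[Si](C)(C)C(C)(C)C)c(OC)c1 | intermediate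
7 | (±)-(1S*,5R*,6R*,7S*)-4,8-dione TBS ether, racemic, enantiomer drawn is the one that ends in 10 | C=CC[C@]12C=C(OC)C(=O)[C@](OC)(C1=O)[C@@H](c1cc(OC)c(O[Si](C)(C)C(C)(C)C)c(OC)c1)[C@@H]2C | intermediate
8 | (±)-(1S*,4R*,5S*,6R*,7S*)-endo-4-alcohol TBS ether, racemic, enantiomer drawn is the one that ends in 10 | C=CC[C@]12C=C(OC)[C@@H](O)[C@](OC)(C1=O)[C@@H](c1cc(OC)c(O[Si](C)(C)C(C)(C)C)c(OC)c1)[C@@H]2C | intermediate
9 | (1S,4R,5S,6R,7S)-4-acetate TBS ether (not isolated) | C=CC[C@]12C=C(OC)[C@@H](OC(C)=O)[C@](OC)(C1=O)[C@@H](c1cc(OC)c(O[Si](C)(C)C(C)(C)C)c(OC)c1)[C@@H]2C | intermediate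
10 | (1S,4R,5S,6R,7S)-1-allyl-6-(4-hydroxy-3,5-dimethoxyphenyl)-3,5-dimethoxy-7-methyl-8-oxobicyclo[3.2.1]oct-2-en-4-yl acetate | C=CC[C@]12C=C(OC)[C@@H](OC(C)=O)[C@](OC)(C1=O)[C@@H](c1cc(OC)c(O)c(OC)c1)[C@@H]2C | target

## Step count and risks

Total steps: 6. Longest linear sequence: 6 (1 → 2 → 3 → 4 → 7 → 8 → 10). Compound 5 enters at step 4.

**Step 6 (the new step).** There are four concerns.
- The neopentyl endo OH may acylate too slowly.
- The endo aryl may compete with the enol ether as the π partner and lower or invert the selectivity. The antipodal catalyst is equally available.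
- A selectivity factor of about 50 is needed for roughly 93 % ee at 40 % conversion, with crystallisation to polish the ee.
- The yield cannot exceed 50 %.

The fallback uses known chemistry, sets out from 8 and returns at 9. Racemic 8 is separated by preparative SFC on an immobilised polysaccharide phase. The single-enantiomer (1S,4R,5S,6R,7S)-endo-4-alcohol TBS ether F4 is acetylated with Ac2O, DMAP and Et3N in CH2Cl2 to give 9. TBAF/AcOH then converts 9 into 10 as in the route.

**Step 4.** The benzylic cation may close on the carbonyl oxygen (formal [3+2]) instead of on C5, or the aryl may end up exo. The fallback sets out from 4 and 6 and returns at 7.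
- The oxygen closure is accepted on purpose. Coupling 4 with 6 under catalytic TfOH in MeCN at 0 °C gives (±)-3a-allyl-2-[4-(tert-butyldimethylsilyloxy)-3,5-dimethoxyphenyl]-5,7-dimethoxy-3-methyl-3,3a-dihydro-1-benzofuran-6(2H)-one (2,3-trans, 3-methyl and 3a-allyl cis) F1.
- This compound is then isomerised with BF3·OEt2 or p-TsOH in CH2Cl2. The benzylic C–O bond ionises and the freed vinylogous acid is C-alkylated at the OMe-bearing carbon.
- This is the known hydrobenzofuranoid-to-bicyclo[3.2.1]octanoid neolignan rearrangement. It keeps C1 and C7 intact and delivers 7.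

**Step 5.** The C8 ketone may be reduced alongside or instead of C4. The fallback sets out from 7 and returns at 9.
- Both carbonyls are reduced with excess NaBH4/CeCl3 in MeOH at 0 °C to the (±)-4-endo,8-diol TBS ether (8-OH predicted on the side of the C6–C7 bridge, configuration of no consequence) F2.
- Under the step 6 catalyst conditions only the allylic C4–OH is acetylated, because the C8 carbinol lies between two quaternary carbons. This gives the (1S,4R,5R,6R,7S)-4-acetoxy-8-hydroxy TBS ether F3, which is separated from the unreacted diol.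
- Dess–Martin periodinane with NaHCO3 in CH2Cl2 re-oxidises C8 to give 9.

## Further compounds

F1 | step 4 | (±)-3a-allyl-2-[4-(tert-butyldimethylsilyloxy)-3,5-dimethoxyphenyl]-5,7-dimethoxy-3-methyl-3,3a-dihydro-1-benzofuran-6(2H)-one, 2,3-trans, 3-Me/3a-allyl cis | C=CC[C@]12C=C(OC)C(=O)C(OC)=C1O[C@@H](c1cc(OC)c(O[Si](C)(C)C(C)(C)C)c(OC)c1)[C@@H]2C
F2 | step 5 | (±)-1-allyl-6-[4-(tert-butyldimethylsilyloxy)-3,5-dimethoxyphenyl]-3,5-dimethoxy-7-methylbicyclo[3.2.1]oct-2-ene-4,8-diol, 4-OH endo, 8-OH toward the C6–C7 bridge | C=CC[C@]12C=C(OC)[C@@H](O)[C@](OC)([C@H]1O)[C@@H](c1cc(OC)c(O[Si](C)(C)C(C)(C)C)c(OC)c1)[C@@H]2C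
F3 | step 5 | single-enantiomer 4-acetoxy-8-hydroxy TBS ether of the target series | C=CC[C@]12C=C(OC)[C@@H](OC(C)=O)[C@](OC)([C@H]1O)[C@@H](c1cc(OC)c(O[Si](C)(C)C(C)(C)C)c(OC)c1)[C@@H]2C
F4 | step 6 | (1S,4R,5S,6R,7S)-endo-4-alcohol TBS ether, single enantiomer of 8 | C=CC[C@]12C=C(OC)[C@@H](O)[C@](OC)(C1=O)[C@@H](c1cc(OC)c(O[Si](C)(C)C(C)(C)C)c(OC)c1)[C@@H]2C
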